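**Plan**

1. Retrosynthesis: after removal of three O-protecting groups, the oxan-4-one ring is cut at C2–C3 and at O1–C6 in a single retro-oxa-[4+2] step. This gives vanillin acetate (O1=C2) and a 2-silyloxy-1,3-diene (C3=C4(OSi)–C5=C6) that already carries C1'. The diene is then cut at C5=C6 (Wittig) back to an α-silyloxy aldehyde from L-tyrosine.
2. Enabling feature: in the six-membered ring O1–C6, the O1–C2 bond is a masked aldehyde C=O, and the C4 ketone with its two flanking CH2 groups (C3, C5) is a masked 2-silyloxydiene. The ring is therefore the adduct of an aryl aldehyde and a four-carbon diene, and both ring stereocentres lie at the two new bonds.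
3. Forward order: the chain C1'–C6–C5–C4–C3 is assembled first (L-tyrosine, then an acetonyl ylide). The pyranone ring is then closed in one intermolecular event, and two deprotections finish the route.
4. Stereochemistry: C1' comes from L-tyrosine (diazotization with net retention). C2 is set by the chiral chromium catalyst (aldehyde face). C6 follows from the endo transition state (2,6-cis), reinforced by the allylic C1'–OTBS group.
5. Helpers: the acetyl group on the vanillin oxygen makes the aryl aldehyde electron-poor enough for a mono-oxygenated diene. The triethylsilyl enol ether carries C4 at the ketone oxidation level. Both are removed after the ring is formed.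

Key step: step 7

Assumption: ring atoms are numbered O1, C2 (aryl-bearing), C3, C4 (C=O), C5, C6, and the side-chain carbinol is C1'. The catalyst antipode is assigned by analogy with the usual facial preference of this catalyst family, recalled rather than verified, and would be checked on the first cycloadduct.

**Route**

Step 1
Reactants: 1 L-tyrosine
Product: 2 (2S)-2-hydroxy-3-(4-hydroxyphenyl)propanoic acid
Conditions: NaNO2, 1 M aq. H2SO4, 0 °C → rt
Reagents that add atoms: water, O
Why: Van Slyke-type diazotization of the α-amino acid proceeds by displacement of N2 by the neighbouring carboxylate to an α-lactone that water reopens, two inversions that amount to retention, so the (S)-centre of 1 becomes the (S)-carbinol that ends as C1' of the target.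

Step 2
Reactants: 2 (2S)-2-hydroxy-3-(4-hydroxyphenyl)propanoic acid
Product: 3 methyl (2S)-2-hydroxy-3-(4-hydroxyphenyl)propanoate
Conditions: MeOH, H2SO4 (cat.), reflux
Reagents that add atoms: methanol, CO
Why: Fischer esterification in excess methanol touches only the carboxyl group, so the α-hydroxy stereocentre and the phenol are unchanged.

Step 3
Reactants: 3 methyl (2S)-2-hydroxy-3-(4-hydroxyphenyl)propanoate
Product: 4 methyl (2S)-2-[(tert-butyldimethylsilyl)oxy]-3-{4-[(tert-butyldimethylsilyl)oxy]phenyl}propanoate
Conditions: TBSCl (2.5 equiv), imidazole, DMF, rt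
Reagents that add atoms: tert-butyldimethylsilyl chloride, CC(C)(C)[Si](C)(C)Cl
Why: Corey silylation converts both the phenol and the secondary alcohol to TBS ethers, which tolerate the hydride, ylide, silyl triflate and Lewis acid of the following steps.

Step 4
Reactants: 4 methyl (2S)-2-[(tert-butyldimethylsilyl)oxy]-3-{4-[(tert-butyldimethylsilyl)oxy]phenyl}propanoate
Product: 5 (2S)-2-[(tert-butyldimethylsilyl)oxy]-3-{4-[(tert-butyldimethylsilyl)oxy]phenyl}propanal
Conditions: i-Bu2AlH (1.1 equiv), CH2Cl2, −78 °C; MeOH, then aq. KNaC4H4O6; crude product used at once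
Reagents that add atoms: none
Why: Partial reduction of an ester with i-Bu2AlH at −78 °C stops at the aluminium hemiacetal, stabilized by the α-silyloxy group, which collapses to the aldehyde only on work-up, and the configurationally labile α-silyloxy aldehyde is taken on without purification.

Step 5
Reactants: 5 (2S)-2-[(tert-butyldimethylsilyl)oxy]-3-{4-[(tert-butyldimethylsilyl)oxy]phenyl}propanal; 6 1-(triphenyl-λ5-phosphanylidene)propan-2-one
Product: 7 (3E,5S)-5-[(tert-butyldimethylsilyl)oxy]-6-{4-[(tert-butyldimethylsilyl)oxy]phenyl}hex-3-en-2-one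
Conditions: CH2Cl2, rt
Reagents that add atoms: none
Why: Wittig olefination with a ketone-stabilized ylide under neutral conditions should give the (E)-enone selectively without epimerizing the α-silyloxy aldehyde.

Step 6
Reactants: 7 (3E,5S)-5-[(tert-butyldimethylsilyl)oxy]-6-{4-[(tert-butyldimethylsilyl)oxy]phenyl}hex-3-en-2-one
Product: 8 (3E,5S)-5-[(tert-butyldimethylsilyl)oxy]-6-{4-[(tert-butyldimethylsilyl)oxy]phenyl}-2-[(triethylsilyl)oxy]hexa-1,3-diene
Conditions: TESOTf, Et3N, Et2O, −78 → 0 °C; rapid filtration through Et3N-deactivated silica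
Reagents that add atoms: triethylsilyl trifluoromethanesulfonate, CC[Si](CC)(CC)OS(=O)(=O)C(F)(F)F
Why: Soft enolization (silyl triflate and tertiary amine) of the methyl ketone removes a proton from its only α-carbon, the methyl group, to give the cross-conjugated 2-silyloxy-1,3-diene with the (E)-alkene and the allylic stereocentre intact.

Step 7
Reactants: 8 (3E,5S)-5-[(tert-butyldimethylsilyl)oxy]-6-{4-[(tert-butyldimethylsilyl)oxy]phenyl}-2-[(triethylsilyl)oxy]hexa-1,3-diene; 9 4-formyl-2-methoxyphenyl acetate (vanillin acetate)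
Product: 11 4-[(2S,6R)-6-[(1S)-1-[(tert-butyldimethylsilyl)oxy]-2-{4-[(tert-butyldimethylsilyl)oxy]phenyl}ethyl]-4-oxooxan-2-yl]-2-methoxyphenyl acetate, via silyl enol ether cycloadduct 10 (not isolated)
Conditions: CrCl(L) (5–10 mol %; trivalent chromium; L = C27H29NO2, the doubly deprotonated Schiff base of (1S,2R)-1-aminoindan-2-ol and 3-(1-adamantyl)-2-hydroxy-5-methylbenzaldehyde), 4 Å MS, acetone (minimum volume), rt; then CH2Cl2, TFA (cat.), moist, 0 °C
Reagents that add atoms: none
Why: The chiral CrCl(L) Lewis acid binds the aldehyde oxygen of 9 anti to the aryl group, and the s-cis diene 8 adds in a concerted but asynchronous oxa-[4+2] cycloaddition in which the nucleophilic CH2 terminus of the silyl enol ether bonds to the carbonyl carbon (C2–C3) while the carbonyl oxygen closes onto the distal diene carbon (O1–C6); acid then protonates C5 of enol ether 10 and releases the C4 ketone. The closest known reaction type is the catalytic asymmetric hetero-Diels–Alder reaction of 2-silyloxydienes with aldehydes under tridentate Schiff-base chromium catalysis. The pyran ring is closed by this intermolecular [4+2] cycloaddition, both ring bonds arising in one suprafacial event and not by cyclization of a chain. C2 is set by the catalyst, the (1S,2R) ligand being expected to expose the Si face of the aldehyde; C6 follows from the endo transition state (aryl endo, metal exo) on the (E)-diene, which places H-2 and H-6 cis; the diene face used is the one anti to the allylic C–OTBS bond with the allylic hydrogen eclipsing the diene, so catalyst and substrate bias are expected to be matched. The step needs cycloaddition to outrun the open-chain Mukaiyama aldol path and needs an aryl aldehyde electrophilic enough for a mono-oxygenated diene: the mild catalyst should secure the former and the electron-withdrawing O-acetyl group (in place of a free or silylated phenol oxygen) the latter. Regiochemistry is fixed by the polarity of the 2-silyloxydiene.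

Step 8
Reactants: 11 4-[(2S,6R)-6-[(1S)-1-[(tert-butyldimethylsilyl)oxy]-2-{4-[(tert-butyldimethylsilyl)oxy]phenyl}ethyl]-4-oxooxan-2-yl]-2-methoxyphenyl acetate
Product: 12 4-[(2S,6R)-6-[(1S)-1-hydroxy-2-(4-hydroxyphenyl)ethyl]-4-oxooxan-2-yl]-2-methoxyphenyl acetate
Conditions: HF·pyridine (excess), THF/pyridine, 0 °C → rt
Reagents that add atoms: none
Why: Fluoride-mediated desilylation with buffered HF·pyridine cleaves the aryl and the secondary alkyl TBS ethers without base, so the β-alkoxy ketone cannot open by retro-oxa-Michael elimination, and the aryl acetate survives and keeps the benzylic C2–O bond deactivated toward acid ionization.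

Step 9
Reactants: 12 4-[(2S,6R)-6-[(1S)-1-hydroxy-2-(4-hydroxyphenyl)ethyl]-4-oxooxan-2-yl]-2-methoxyphenyl acetate
Product: 13 (2S,6R)-2-(4-hydroxy-3-methoxyphenyl)-6-[(1S)-1-hydroxy-2-(4-hydroxyphenyl)ethyl]oxan-4-one
Conditions: K2CO3 (cat.), MeOH, 0 °C, short reaction time; pH 7 buffer
Reagents that add atoms: none
Why: Carbonate-catalysed transesterification (Zemplén-type methanolysis) removes the phenolic acetate, the most labile ester type, at 0 °C, conditions expected to be too mild for β-elimination of the ring oxygen, and the 2,6-cis arrangement is in any case the thermodynamic one.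

**Compound list**

1 | L-tyrosine | N[C@@H](Cc1ccc(O)cc1)C(=O)O | starting material
2 | (2S)-2-hydroxy-3-(4-hydroxyphenyl)propanoic acid | O[C@@H](Cc1ccc(O)cc1)C(=O)O | intermediate
3 | methyl (2S)-2-hydroxy-3-(4-hydroxyphenyl)propanoate | COC(=O)[C@@H](O)Cc1ccc(O)cc1 | intermediate
4 | methyl (2S)-2-[(tert-butyldimethylsilyl)oxy]-3-{4-[(tert-butyldimethylsilyl)oxy]phenyl}propanoate | COC(=O)[C@@H](O[Si](C)(C)C(C)(C)C)Cc1ccc(O[Si](C)(C)C(C)(C)C)cc1 | intermediate
5 | (2S)-2-[(tert-butyldimethylsilyl)oxy]-3-{4-[(tert-butyldimethylsilyl)oxy]phenyl}propanal | O=C[C@@H](O[Si](C)(C)C(C)(C)C)Cc1ccc(O[Si](C)(C)C(C)(C)C)cc1 | intermediate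
6 | 1-(triphenyl-λ5-phosphanylidene)propan-2-one | CC(=O)C=P(c1ccccc1)(c1ccccc1)c1ccccc1 | starting material
7 | (3E,5S)-5-[(tert-butyldimethylsilyl)oxy]-6-{4-[(tert-butyldimethylsilyl)oxy]phenyl}hex-3-en-2-one | CC(=O)/C=C/[C@@H](O[Si](C)(C)C(C)(C)C)Cc1ccc(O[Si](C)(C)C(C)(C)C)cc1 | intermediate
8 | (3E,5S)-5-[(tert-butyldimethylsilyl)oxy]-6-{4-[(tert-butyldimethylsilyl)oxy]phenyl}-2-[(triethylsilyl)oxy]hexa-1,3-diene | C=C(O[Si](CC)(CC)CC)/C=C/[C@@H](O[Si](C)(C)C(C)(C)C)Cc1ccc(O[Si](C)(C)C(C)(C)C)cc1 | intermediate
9 | 4-formyl-2-methoxyphenyl acetate (vanillin acetate) | CC(=O)Oc1ccc(C=O)cc1OC | starting material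
10 | 4-[(2S,6R)-6-[(1S)-1-[(tert-butyldimethylsilyl)oxy]-2-{4-[(tert-butyldimethylsilyl)oxy]phenyl}ethyl]-4-[(triethylsilyl)oxy]-3,6-dihydro-2H-pyran-2-yl]-2-methoxyphenyl acetate | COc1cc([C@@H]2CC(O[Si](CC)(CC)CC)=C[C@H]([C@@H](O[Si](C)(C)C(C)(C)C)Cc3ccc(O[Si](C)(C)C(C)(C)C)cc3)O2)ccc1OC(C)=O | intermediate
11 | 4-[(2S,6R)-6-[(1S)-1-[(tert-butyldimethylsilyl)oxy]-2-{4-[(tert-butyldimethylsilyl)oxy]phenyl}ethyl]-4-oxooxan-2-yl]-2-methoxyphenyl acetate | COc1cc([C@@H]2CC(=O)C[C@H]([C@@H](O[Si](C)(C)C(C)(C)C)Cc3ccc(O[Si](C)(C)C(C)(C)C)cc3)O2)ccc1OC(C)=O | intermediate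
12 | 4-[(2S,6R)-6-[(1S)-1-hydroxy-2-(4-hydroxyphenyl)ethyl]-4-oxooxan-2-yl]-2-methoxyphenyl acetate | COc1cc([C@@H]2CC(=O)C[C@H]([C@@H](O)Cc3ccc(O)cc3)O2)ccc1OC(C)=O | intermediate
13 | (2S,6R)-2-(4-hydroxy-3-methoxyphenyl)-6-[(1S)-1-hydroxy-2-(4-hydroxyphenyl)ethyl]oxan-4-one | COc1cc([C@@H]2CC(=O)C[C@H]([C@@H](O)Cc3ccc(O)cc3)O2)ccc1O | target

**Totals**

Total step count: 9. Longest linear sequence: 9 steps (1 → 13); compounds 6 and 9 are purchased.

**Steps most likely to fail**

Step 7. The cycloaddition may stall because the aryl aldehyde is a weak heterodienophile for a mono-oxygenated diene. It may also leak into open-chain silyl-transfer aldol products, or show eroded facial selectivity if catalyst and allylic stereocentre are not matched as expected. The fallback makes the two ring bonds one after the other and sets out from enone 7. The methyl group of 7 is enolized with (+)-Ipc2BCl and Et3N in Et2O at −78 °C and the boron enolate is combined with 9. The borane antipode is to be confirmed on the first adduct, and a non-oxidative diethanolamine work-up spares the aryl acetate. This should give the β-hydroxy enone 4-[(1S,4E,6S)-6-[(tert-butyldimethylsilyl)oxy]-7-{4-[(tert-butyldimethylsilyl)oxy]phenyl}-1-hydroxy-3-oxohept-4-en-1-yl]-2-methoxyphenyl acetate F1. A 6-endo oxa-Michael closure under thermodynamic control (Amberlyst-15, CH2Cl2, rt) then places both ring substituents equatorial, so C6 follows C2, and the sequence comes back to the route at ketone 11.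

Step 9. Base may trigger retro-oxa-Michael opening of the β-alkoxy ketone during methanolysis, with scrambling of C2 and C6 on reclosure or loss of material. The fallback changes the activating group on the vanillin oxygen to one that leaves by neutral hydrogenolysis and sets out from diene 8. Vanillin and benzyl chloroformate (Et3N, CH2Cl2) give benzyl (4-formyl-2-methoxyphenyl) carbonate F2. F2 is taken with 8 through the conditions of step 7 to the silyl enol ether cycloadduct F3 (not isolated) and on to the benzyl carbonate ketone F4. F4 is desilylated as in step 8 to the desilylated benzyl carbonate F5. H2 over Pd/C (EtOAc, rt, 1 atm) then cleaves the benzyl carbonate with loss of toluene and CO2, and the sequence comes back to the route at target 13 without any basic step.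

Step 4. Partial reduction may over-reduce to the primary alcohol, or the α-silyloxy aldehyde may epimerize during work-up and handling. The fallback sets out from ester 4. It is reduced fully with excess i-Bu2AlH (CH2Cl2, −78 → 0 °C; a non-basic hydride, so that silyl migration is avoided) to (2S)-2-[(tert-butyldimethylsilyl)oxy]-3-{4-[(tert-butyldimethylsilyl)oxy]phenyl}propan-1-ol F6. F6 is oxidized with Dess–Martin periodinane (NaHCO3, CH2Cl2) in the presence of ylide 6, so that aldehyde 5 is trapped as it forms. The sequence comes back to the route at enone 7.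

**Further compounds**

F1 | step 7 | 4-[(1S,4E,6S)-6-[(tert-butyldimethylsilyl)oxy]-7-{4-[(tert-butyldimethylsilyl)oxy]phenyl}-1-hydroxy-3-oxohept-4-en-1-yl]-2-methoxyphenyl acetate | COc1cc([C@@H](O)CC(=O)/C=C/[C@@H](O[Si](C)(C)C(C)(C)C)Cc2ccc(O[Si](C)(C)C(C)(C)C)cc2)ccc1OC(C)=O
F2 | step 9 | benzyl (4-formyl-2-methoxyphenyl) carbonate | COc1cc(C=O)ccc1OC(=O)OCc1ccccc1
F3 | step 9 | benzyl {4-[(2S,6R)-6-[(1S)-1-[(tert-butyldimethylsilyl)oxy]-2-{4-[(tert-butyldimethylsilyl)oxy]phenyl}ethyl]-4-[(triethylsilyl)oxy]-3,6-dihydro-2H-pyran-2-yl]-2-methoxyphenyl} carbonate | COc1cc([C@@H]2CC(O[Si](CC)(CC)CC)=C[C@H]([C@@H](O[Si](C)(C)C(C)(C)C)Cc3ccc(O[Si](C)(C)C(C)(C)C)cc3)O2)ccc1OC(=O)OCc1ccccc1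
F4 | step 9 | benzyl {4-[(2S,6R)-6-[(1S)-1-[(tert-butyldimethylsilyl)oxy]-2-{4-[(tert-butyldimethylsilyl)oxy]phenyl}ethyl]-4-oxooxan-2-yl]-2-methoxyphenyl} carbonate | COc1cc([C@@H]2CC(=O)C[C@H]([C@@H](O[Si](C)(C)C(C)(C)C)Cc3ccc(O[Si](C)(C)C(C)(C)C)cc3)O2)ccc1OC(=O)OCc1ccccc1
F5 | step 9 | benzyl {4-[(2S,6R)-6-[(1S)-1-hydroxy-2-(4-hydroxyphenyl)ethyl]-4-oxooxan-2-yl]-2-methoxyphenyl} carbonate | COc1cc([C@@H]2CC(=O)C[C@H]([C@@H](O)Cc3ccc(O)cc3)O2)ccc1OC(=O)OCc1ccccc1
F6 | step 4 | (2S)-2-[(tert-butyldimethylsilyl)oxy]-3-{4-[(tert-butyldimethylsilyl)oxy]phenyl}propan-1-ol | OC[C@@H](O[Si](C)(C)C(C)(C)C)Cc1ccc(O[Si](C)(C)C(C)(C)C)cc1
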